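The violet run, which is this very flask followed so far, shows 31.6% of left-handed product at 20.0 min and 37.0% at 120 min. You are asked about 5.0% conversion, less than that first reading, so no reading shows that moment directly.

| setting | violet | flask |
|---|---|---|
| left-handed substrate | 20 mM | 20 mM |
| right-handed substrate | 20 mM | 20 mM |
| partner | 30 mM | 30.0 mM |
| protic impurity | 4 mM | 4.00 mM |
| free catalyst | 0.14 mM | 0.14 mM |
| stray impurity | 54 µM | 54 µM |
| remark | the very flask that is asked about, followed so far |  |

- violet (time / min: left-handed product / %): 20.0: 31.6; 40.0: 34.3; 60.0: 36.3; 80.0: 36.3; 90.0: 38.5; 120: 37.0

(each reading ± 1 percentage point)

- free catalyst is single-handed; left-handed substrate and right-handed substrate are mirror images of each other, charged as a racemate, each of them at the stated concentration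
- steps thought possible: partner + free catalyst + left-handed substrate -> free catalyst + left-handed product; partner + free catalyst + right-handed substrate -> free catalyst + right-handed product; free catalyst + stray impurity -> spent catalyst; partner + protic impurity -> quenched reagent
- no earlier run changes the charge of free catalyst; that part of a forecast is a guess
- no earlier run changes the charge of partner; that part of a forecast is a guess

- apparent order in free catalyst when 5.0% of the left-handed substrate and right-handed substrate together are converted (percent change of the rate of making left-handed product for one percent more free catalyst charged)
- apparent order in partner when 5.0% of the left-handed substrate and right-handed substrate together are converted (percent change of the rate of making left-handed product for one percent more partner charged)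
- factor on the rate of making left-handed product when 5.0% of the left-handed substrate and right-handed substrate together are converted if partner is charged twice over

For the catalyst in this flask, two amounts count: the 0.14 mM of free catalyst charged, and the 86.0 µM that survive if each of the 54 µM of stray impurity, less than the catalyst charged, takes one catalyst away. The impurity acts like a fixed offset on an input. One percent more catalyst charged adds the same amount to the survivors, and that is a larger percentage of them. My own reckoning therefore takes the rate as proportional to the survivors, which makes the order in free catalyst the charge over the survivors, the titration order 1.63. This assumes that the loss of catalyst is over by the moment asked about, which lies before the first reading, but I commit to it.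

The forecast gives 1.3 for free catalyst, lower than my figure, along with 1.18 for partner and a factor of 2.2 for doubling partner. On the catalyst it says: “The data cannot settle this, so I take an intermediate value”.

The flask gives 1.7 for free catalyst, 1.1 for partner and 2.19 for doubling partner.

    partner + free catalyst + left-handed substrate → free catalyst + left-handed product (k = 640 M⁻² s⁻¹)
    partner + free catalyst + right-handed substrate → free catalyst + right-handed product (k = 360 M⁻² s⁻¹)
    free catalyst + stray impurity → spent catalyst (k = 1500 M⁻¹ s⁻¹)
    partner + protic impurity → quenched reagent (k = 0.200 M⁻¹ s⁻¹)

This flask reaches 5.0% conversion at 0.634 min, and the catalyst's loss time with stray impurity as charged, 0.206 min, is about a third of that. The inverse of the titration order, 61.3%, is the share of catalyst expected to survive, and at 1.00 h this flask holds 61.4% as free catalyst and 38.6% as spent catalyst.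

All runs are calculated for substances that don't exist, noise included.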